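The runs were generated by integration with constants of no real substance.

Before I commit this flask to 5.0 h, I want one number for its catalyst, since gamma, theta and the flask differ in their impurity charge.

| setting | gamma | theta | flask |
|---|---|---|---|
| left-handed substrate | 42 mM | 42 mM | 42 mM |
| right-handed substrate | 42 mM | 42 mM | 42 mM |
| reagent | 4 equiv (fed, over 25 min) | 4 equiv (fed, over 25 min) | 4.00 equiv (fed, over 25 min) |
| free catalyst | 7.3 mol% | 7.3 mol% | 7.3 mol% |
| racemization catalyst | 0.05 mol% | 0.05 mol% | 0.05 mol% |
| impurity | 0.74 mM | 1.7 mM | 1.1 mM |
| remark | run made earlier | run made earlier |  |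
| time |  |  | 5.0 h |

| run | time / h | left-handed product / % | right-handed product / % | left-handed substrate / % |
|---|---|---|---|---|
| gamma | 0.250 | 4.5 | 0.3 | 47.5 |
| gamma | 0.833 | 20.5 | 0 | 38.6 |
| gamma | 1.33 | 31.7 | 0 | 32.6 |
| gamma | 2.00 | 43.5 | 0 | 26.9 |
| gamma | 3.00 | 59.2 | 0.1 | 20.9 |
| gamma | 4.00 | 67.4 | 0.1 | 15.4 |
| theta | 0.333 | 1.7 | 0.3 | 48.5 |
| theta | 0.500 | 7.9 | 0 | 47.3 |
| theta | 0.833 | 13.3 | 0.6 | 44.2 |
| theta | 1.33 | 20.6 | 0 | 38.1 |
| theta | 2.50 | 38.1 | 1.5 | 32.6 |
| theta | 4.00 | 50.2 | 1.2 | 23.7 |

(standard deviation of a reading: 1 percentage point)

- excess of left-handed product over right-handed product in the product at 6.0 min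
- excess of left-handed product over right-handed product in the product at 5.0 h
- part of the left-handed substrate and right-handed substrate charged together that has reacted at 5.0 h

- free catalyst is single-handed; left-handed substrate and right-handed substrate are mirror images of each other, charged as a racemate, each of them at the stated concentration
- what was read earlier has a scatter of 1 percentage point, one standard deviation
- an excess is the difference of the two amounts in percent of their sum
- an excess is below zero if the other one leads

Gamma's left-handed product reads 67.4 % at 4.00 h, past the half of the charge that the left-handed substrate brought, so the hands exchange (a dynamic kinetic resolution) and I treat the substrate as one pool, twice the left-handed reading.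

The working catalyst, 4.68 % of the left-handed substrate charge in the flask, is the free catalyst charge less one free catalyst for each impurity charged. Gamma has 5.54 % and theta 3.25 %. If the rate follows it, clocks scale by the ratio of two working catalysts. Theta at 4.00 h sits at 2.35 h on gamma's clock, and its 52.6 % reacted lies between gamma's 46.2 % at 2.00 h and 58.2 % at 3.00 h.

The flask at 5.0 h is then gamma at 4.23 h. From below, gamma had reacted 69.2 % at 4.00 h, which is earlier. From above, gamma's average first-order constant 0.294 h⁻¹, read off that reading and carried on from it, gives 71.2 %. That end reads high, since gamma's late slope is 0.279 h⁻¹. Each end carries twice the scatter of a reading. My bracket covers conversion, not the excesses.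

The forecast gives 71 % (65 % to 76 %), at the top of my bracket, and excesses of 96 % and 98 %, holding that “Impurity seems to remove active catalyst roughly stoichiometrically”.

The flask gives excesses of 98.7 % and 98.7 %, and 70.3 % reacted, inside my bracket.

    reagent + free catalyst + right-handed substrate → free catalyst + right-handed product (k = 0.220 M⁻² min⁻¹)
    left-handed substrate + racemization catalyst ⇌ right-handed substrate + racemization catalyst, rate k2*[racemization catalyst]*[left-handed substrate] forward; the back reaction follows from the equilibrium constant (k = 64000 M⁻¹ min⁻¹)
    free catalyst + impurity → spent catalyst A (k = 170 M⁻¹ min⁻¹)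
    2 racemization catalyst → spent catalyst B (k = 940 M⁻¹ min⁻¹)
    reagent + free catalyst + left-handed substrate → free catalyst + left-handed product (k = 33.0 M⁻² min⁻¹)

At 5.00 h the flask's free catalyst stands at 64.1 % of its charge, and my working catalyst is 64.1 % of that same charge. The forecast is wrong if a run of this recipe ends outside its range, for instance above 76 %. A changed charge goes there: the neighbour flask has 12 mol% of free catalyst. Its working catalyst is 9.38 %, which puts it at 8.47 h on gamma's clock, past gamma's readings, so I have an upper end only: 91.7 %. That neighbour flask ends with 88.1 % reacted.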